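**Retrosynthetic overview**
- Numbering (labdane type): ring A = C1–C5/C10, ring B = C5–C10, C11 = CH2 on C9, C12–C15 = side chain up to CO2H, C18 = first CH2 of the 4-methylpent-3-enyl arm on C4.
- Enabling feature: the tetrasubstituted C8=C9 alkene of ring B with its exocyclic C11H2 is a quenched C8–C9–C11 allyl cation. C12 is the γ-carbon of a senecioate (3-methylbut-2-enoate) dienolate, so C11–C12 is the head-to-tail prenyl-transfer seam of the biosynthesis.
- Key disconnection: C11–C12, C9–C10 and C4–C5 are cut at once. This gives an acyclic C20 (3S,4S)-epoxy-ene-allene (allene C8=C9=C11 as cation terminator) and a C5 silyl dienolate. Forward, ring A forms first, ring B second, then the chain is joined, all in one flask.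
- The epoxide comes from (E)-geranylacetone: ethynylation and allene formation at the ketone end; allylic oxidation, Sharpless epoxidation and prenyl coupling at C18 at the other end.
- After the key step only the C3 oxygen (Barton–McCombie) and the methyl ester have to go.

Key step: step 8

Remark: commercial (E)-geranylacetone is taken as the isomerically pure E compound. The ketene acetal geometry of 11 is left open because it does not reach the product.

Step 1
Reactants: 1 (E)-geranylacetone
Product: 3 methyl (6E)-3,7,11-trimethyldodeca-6,10-dien-1-yn-3-yl carbonate (racemic at the carbinol carbon), via bromomagnesium alkoxide 2 (not isolated)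
Conditions: HC≡CMgBr (1.3 equiv), THF, 0 °C; then ClCO2Me (2 equiv), 0 °C to rt
Reagents that add atoms: ethynylmagnesium bromide C#C[Mg]Br; methyl chloroformate COC(=O)Cl
Why: 1,2-Addition of an alkynyl Grignard reagent to the methyl ketone followed by O-acylation of the tertiary alkoxide in the same flask should give the propargylic carbonate; the new carbinol centre is racemic and is erased in step 3.

Step 2
Reactants: 3 propargylic methyl carbonate
Product: 4 methyl (6E,10E)-12-hydroxy-3,7,11-trimethyldodeca-6,10-dien-1-yn-3-yl carbonate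
Conditions: SeO2 (0.3 equiv), t-BuOOH (3 equiv), salicylic acid (0.1 equiv), CH2Cl2, 0 °C to rt
Reagents that add atoms: tert-butyl hydroperoxide CC(C)(C)OO
Why: Selenium dioxide allylic oxidation (Riley type, ene reaction then [2,3]-shift, t-BuOOH as reoxidant) attacks the most accessible, terminal trisubstituted alkene and oxidises its E methyl group, while alkyne and carbonate are inert and no allene is present yet.

Step 3
Reactants: 4 hydroxy propargylic carbonate
Product: 5 (2E,6E)-2,6,10-trimethyldodeca-2,6,10,11-tetraen-1-ol
Conditions: Pd2(dba)3·CHCl3 (2.5 mol %), n-Bu3P (10 mol %), HCO2NH4 (2 equiv), THF, rt to 40 °C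
Reagents that add atoms: none
Why: Palladium-catalysed formate hydrogenolysis of a tertiary propargylic carbonate with a terminal alkyne runs through an allenylpalladium hydride and should give the 1,1-disubstituted allene, removing the racemic centre, while the free allylic alcohol is not ionised by Pd(0).

Step 4
Reactants: 5 allenyl dienol
Product: 6 [(2S,3S)-3-[(3E)-3,7-dimethylnona-3,7,8-trien-1-yl]-2-methyloxiran-2-yl]methanol
Conditions: Ti(Oi-Pr)4 (10 mol %), L-(+)-diethyl tartrate (12 mol %), t-BuOOH (2 equiv), 4 Å MS, CH2Cl2, −20 °C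
Reagents that add atoms: tert-butyl hydroperoxide CC(C)(C)OO
Why: Sharpless asymmetric epoxidation: the allylic hydroxyl group binds titanium so that only this alkene reacts, L-(+)-tartrate delivers oxygen to the face that gives the (2S,3S)-epoxide (future C4 and C3), and the syn addition keeps CH2OH trans to the chain.

Step 5
Reactants: 6 epoxy alcohol
Product: 7 [(2S,3S)-3-[(3E)-3,7-dimethylnona-3,7,8-trien-1-yl]-2-methyloxiran-2-yl]methyl 4-methylbenzenesulfonate
Conditions: TsCl (1.3 equiv), Et3N (2 equiv), DMAP (5 mol %), CH2Cl2, 0 °C
Reagents that add atoms: 4-toluenesulfonyl chloride Cc1ccc(cc1)S(=O)(=O)Cl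
Why: Sulfonylation of the primary alcohol under mild base turns C18 into an electrophile and leaves epoxide, alkene and allene untouched.

Step 6
Reactants: 7 epoxy tosylate
Product: 8 (2S,3S)-3-[(3E)-3,7-dimethylnona-3,7,8-trien-1-yl]-2-methyl-2-(4-methylpent-3-en-1-yl)oxirane
Conditions: prenylmagnesium chloride (3 equiv), CuI (20 mol %), THF, −40 to −10 °C
Reagents that add atoms: prenylmagnesium chloride CC(C)=CC[Mg]Cl
Why: Copper-catalysed sp3–sp3 coupling of a Grignard reagent with a primary tosylate, known for 2,3-epoxy tosylates, should displace the sulfonate faster than the trisubstituted epoxide opens, the allylcopper species coupling through its primary carbon; both stereocentres are untouched.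

Step 7
Reactants: 9 methyl 3-methylbut-2-enoate
Product: 11 1-methoxy-3-methyl-1-(trimethylsilyloxy)buta-1,3-diene, via lithium dienolate 10 (not isolated)
Conditions: LDA (1.1 equiv), THF, −78 °C; then Me3SiCl (1.2 equiv), −78 °C to rt; distillation
Reagents that add atoms: chlorotrimethylsilane C[Si](C)(C)Cl
Why: Kinetic γ-deprotonation of the senecioate with LDA and O-silylation of the extended enolate is the standard route to this silyl dienolate; the geometry of the ketene acetal is of no consequence.

Step 8
Reactants: 8 (2S,3S)-epoxy-ene-allene; 11 silyl dienolate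
Product: 14 methyl (2E)-5-[(4aR,5S,6S,8aS)-6-hydroxy-2,5,8a-trimethyl-5-(4-methylpent-3-en-1-yl)-3,4,4a,5,6,7,8,8a-octahydronaphthalen-1-yl]-3-methylpent-2-enoate (3β-hydroxy ester), via bicyclic allyl cation triflate 12 (not isolated), via 3-O-trimethylsilyl ether 13 (not isolated)
Conditions: 11 (3 equiv), TMSOTf (0.3 equiv), CH2Cl2, −78 °C, slow addition of 8; then 1 M HCl, THF, 0 °C
Reagents that add atoms: none
Why: Proposed new method: Me3Si+ from TMSOTf silylates the epoxide oxygen of 8, C5 of the C5=C10 alkene opens the C4–O bond from the rear, the central allene carbon C9 takes up the charge developing at C10, and the C8 cation left behind becomes the C8–C9–C11 allyl cation 12 as ring B flattens; the γ-carbon (C12) of 11 then adds to its CH2 end C11 and the silyloxycarbenium ion returns Me3Si+ to triflate, so that TMSOTf is only a chain carrier and 8 and 11 add up to 13 without loss of an atom (acid work-up frees the C3 hydroxyl). The closest known reaction types are the epoxide-initiated polyene carbocyclisation promoted by silyl triflates or alkylaluminium chlorides and ended by silyl enol ethers or propargylsilanes, the attack of proton and carbon electrophiles at the central carbon of 1,1-dialkylallenes, and the SN1-type γ-alkylation of silyl dienolates by allyl cations (vinylogous Mukaiyama type), which is the laboratory form of the head-to-tail prenyl transfer of the biosynthesis; new are the allene as terminator and the capture by an external carbon nucleophile. Ring A closes 6-endo at the epoxide (attack at the distal, tertiary carbon C4, both epoxide carbons in the ring) and ring B closes 6-endo with respect to the C8=C9 π bond of the allene, both in a chair–chair fold. C4 is set by inversion at the epoxide carbon, which places the arm that is trans to C2 in 8 equatorial (α) and the methyl group axial (β); C5 (α-H) and C10 (β-CH3) are set by anti addition across the E alkene in the chair fold, and the absolute sense of all three follows from the (2S,3S)-epoxide, whose C3–O bond must stay equatorial. The step needs cyclisation before capture, attack at C11 and not at C8, γ- and not α-attack of 11, and E geometry: only the C5=C10 alkene reaches C4 through a six-membered chair (the arm alkene would have to form a four-membered ring) and the fully substituted C4 is shielded against bimolecular attack, C11 is an open CH2 whereas C8 is tertiary and attack there would forgo the tetrasubstituted alkene, the terminal CH2 of 11 carries the largest HOMO coefficient and the least hindrance, and 11 reacts through its s-trans conformer in an open transition state, which puts C12 trans to the ester. 11 in excess also takes up adventitious TfOH, so that the acid-sensitive trisubstituted arm alkene is not protonated.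

Step 9
Reactants: 14 3β-hydroxy ester
Product: 15 O-(imidazol-1-ylthiocarbonyl) derivative of 14 (configuration unchanged)
Conditions: 1,1'-thiocarbonyldiimidazole (2 equiv), DMAP (10 mol %), ClCH2CH2Cl, 80 °C
Reagents that add atoms: 1,1'-thiocarbonyldiimidazole S=C(n1ccnc1)n1ccnc1
Why: Acylation of the hindered equatorial C3 alcohol with thiocarbonyldiimidazole under neutral conditions prepares the Barton–McCombie deoxygenation without touching the enoate.

Step 10
Reactants: 15 imidazolyl thiocarbamate
Product: 16 methyl (2E)-5-[(4aS,5S,8aS)-2,5,8a-trimethyl-5-(4-methylpent-3-en-1-yl)-3,4,4a,5,6,7,8,8a-octahydronaphthalen-1-yl]-3-methylpent-2-enoate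
Conditions: n-Bu3SnH (2 equiv, 0.5 M), PhSeSePh (10 mol %), AIBN (10 mol %), benzene, 80 °C
Reagents that add atoms: none
Why: Barton–McCombie deoxygenation; benzeneselenol formed in situ from PhSeSePh is a far faster hydrogen donor than the stannane and should quench the C3 radical before it can add 5-exo to the arm alkene, and C4, C5 and C10 are not involved.

Step 11
Reactants: 16 methyl ester
Product: 18 (2E)-5-[(4aS,5S,8aS)-2,5,8a-trimethyl-5-(4-methylpent-3-en-1-yl)-3,4,4a,5,6,7,8,8a-octahydronaphthalen-1-yl]-3-methylpent-2-enoic acid (target), via lithium carboxylate 17 (not isolated)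
Conditions: LiOH·H2O (5 equiv), THF/MeOH/H2O, 50 °C; then 1 M HCl to pH 3
Reagents that add atoms: lithium hydroxide [Li+].[OH-]
Why: Saponification of the β,β-disubstituted enoate with hydroxide and acidification should give the acid with retention of the E geometry, since no deconjugation is expected under these mild conditions.

**Compound list**
1 | (E)-geranylacetone, (5E)-6,10-dimethylundeca-5,9-dien-2-one | CC(C)=CCC/C(C)=C/CCC(C)=O | starting material
2 | bromomagnesium (6E)-3,7,11-trimethyldodeca-6,10-dien-1-yn-3-olate (racemic) | CC(C)=CCC/C(C)=C/CCC(C)(O[Mg]Br)C#C | intermediate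
3 | methyl (6E)-3,7,11-trimethyldodeca-6,10-dien-1-yn-3-yl carbonate (racemic) | CC(C)=CCC/C(C)=C/CCC(C)(OC(=O)OC)C#C | intermediate
4 | methyl (6E,10E)-12-hydroxy-3,7,11-trimethyldodeca-6,10-dien-1-yn-3-yl carbonate (racemic) | OC/C(C)=C/CC/C(C)=C/CCC(C)(OC(=O)OC)C#C | intermediate
5 | (2E,6E)-2,6,10-trimethyldodeca-2,6,10,11-tetraen-1-ol | OC/C(C)=C/CC/C(C)=C/CCC(C)=C=C | intermediate
6 | [(2S,3S)-3-[(3E)-3,7-dimethylnona-3,7,8-trien-1-yl]-2-methyloxiran-2-yl]methanol | OC[C@]1(C)O[C@H]1CC/C(C)=C/CCC(C)=C=C | intermediate
7 | tosylate of 6 | Cc1ccc(cc1)S(=O)(=O)OC[C@]2(C)O[C@H]2CC/C(C)=C/CCC(C)=C=C | intermediate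
8 | (2S,3S)-3-[(3E)-3,7-dimethylnona-3,7,8-trien-1-yl]-2-methyl-2-(4-methylpent-3-en-1-yl)oxirane | CC(C)=CCC[C@]1(C)O[C@H]1CC/C(C)=C/CCC(C)=C=C | intermediate
9 | methyl 3-methylbut-2-enoate (methyl senecioate) | CC(C)=CC(=O)OC | starting material
10 | lithium dienolate of 9 | C=C(C)C=C(OC)[O-].[Li+] | intermediate
11 | 1-methoxy-3-methyl-1-(trimethylsilyloxy)buta-1,3-diene (ketene acetal geometry open) | C=C(C)C=C(OC)O[Si](C)(C)C | intermediate
12 | 3β-trimethylsilyloxy bicyclic C8–C9–C11 allyl cation, triflate ion pair (4β,10β-dimethyl, 4α-arm, 5α-H) | CC(C)=CCC[C@]1(C)[C@@H](O[Si](C)(C)C)CC[C@]2(C)C(=C)[C+](C)CC[C@@H]12.[O-]S(=O)(=O)C(F)(F)F | intermediate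
13 | 3-O-trimethylsilyl ether of 14 | CC(C)=CCC[C@]1(C)[C@@H](O[Si](C)(C)C)CC[C@]2(C)C(CC/C(C)=C/C(=O)OC)=C(C)CC[C@@H]12 | intermediate
14 | methyl (2E)-5-[(4aR,5S,6S,8aS)-6-hydroxy-2,5,8a-trimethyl-5-(4-methylpent-3-en-1-yl)-3,4,4a,5,6,7,8,8a-octahydronaphthalen-1-yl]-3-methylpent-2-enoate | CC(C)=CCC[C@]1(C)[C@@H](O)CC[C@]2(C)C(CC/C(C)=C/C(=O)OC)=C(C)CC[C@@H]12 | intermediate
15 | O-(imidazol-1-ylthiocarbonyl) derivative of 14 | CC(C)=CCC[C@]1(C)[C@@H](OC(=S)n3ccnc3)CC[C@]2(C)C(CC/C(C)=C/C(=O)OC)=C(C)CC[C@@H]12 | intermediate
16 | methyl ester of the target, (4aS,5S,8aS), 2E | CC(C)=CCC[C@]1(C)CCC[C@]2(C)C(CC/C(C)=C/C(=O)OC)=C(C)CC[C@@H]12 | intermediate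
17 | lithium carboxylate of the target | CC(C)=CCC[C@]1(C)CCC[C@]2(C)C(CC/C(C)=C/C(=O)[O-])=C(C)CC[C@@H]12.[Li+] | intermediate
18 | (2E)-5-[(4aS,5S,8aS)-2,5,8a-trimethyl-5-(4-methylpent-3-en-1-yl)-3,4,4a,5,6,7,8,8a-octahydronaphthalen-1-yl]-3-methylpent-2-enoic acid | CC(C)=CCC[C@]1(C)CCC[C@]2(C)C(CC/C(C)=C/C(=O)O)=C(C)CC[C@@H]12 | target

Total step count: 11. Longest linear sequence: 10 (steps 1–6 and 8–11).

**Steps most likely to fail**

1. Step 8 (labelled step).
   - Risk: loss of a proton from the C10 cation or from the allyl cation before the next bond forms, bimolecular opening of the silylated epoxide by the dienolate, or leakage into the Z enoate.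
   - Fallback (known chemistry, join first and cyclise last) sets out from 8 and comes back at 14. Hydroboration of the allene with 9-BBN places boron on the CH2 terminus, as in the preparation of prenylboranes. Perborate oxidation should then give the allylic alcohol F1. Its C8=C9 geometry is of no consequence, because both carbons end up in the tetrasubstituted alkene.
   - CBr4/PPh3 gives the allylic bromide F2.
   - Alkylation of the dianion of methyl acetoacetate at its γ-carbon makes the same C11–C12 bond and gives the β-keto ester F3.
   - NaH/ClP(O)(OEt)2 gives the (Z)-enol phosphate F4. Me2CuLi replaces phosphate by methyl with retention to give the acyclic (2E)-epoxy ester F5.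
   - MeAlCl2 (CH2Cl2, −78 °C) then closes rings A and B in a classical epoxide-initiated bicyclisation that stops at the electron-poor enoate.
   - Proton loss should give 14 together with the Δ7 isomer F6, which is converged on 14 by acid equilibration (TsOH, benzene), the usual way to reach the tetrasubstituted ring-B alkene in the labdane series.

2. Step 6.
   - Risk: competing opening of the epoxide at C3, slow displacement at the hindered C18, and coupling of the allyl nucleophile through its tertiary end.
   - Fallback (stabilised carbanion instead of allylcopper) sets out from 7 and comes back at 8. Lithiated prenyl phenyl sulfone (n-BuLi, THF/DMPU, −78 °C) is alkylated by 7 at the sulfone carbon only, which gives the allylic sulfone F7. The sulfonyl group is then removed reductively (Na/Hg, Na2HPO4, MeOH, −20 °C) to give 8.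

3. Step 10.
   - Risk: 5-exo cyclisation of the C3 radical onto the arm alkene, and hydrostannylation.
   - Fallback (ionic instead of radical removal of the oxygen) sets out from 14 and comes back at 16. Dess–Martin oxidation gives the 3-ketone F8, and TsNHNH2 (EtOH, heat) gives the tosylhydrazone F9. Reduction with catecholborane followed by NaOAc·3H2O turns C3 into CH2 without touching the enoate.

**Further compounds**
F1 | step 8 | (6E)-9-[(2S,3S)-3-methyl-3-(4-methylpent-3-en-1-yl)oxiran-2-yl]-3,7-dimethylnona-2,6-dien-1-ol (C2=C3 geometry open) | CC(C)=CCC[C@]1(C)O[C@H]1CC/C(C)=C/CCC(C)=CCO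
F2 | step 8 | allylic bromide from F1 | CC(C)=CCC[C@]1(C)O[C@H]1CC/C(C)=C/CCC(C)=CCBr
F3 | step 8 | methyl β-keto ester from F2 and the acetoacetate dianion | CC(C)=CCC[C@]1(C)O[C@H]1CC/C(C)=C/CCC(C)=CCCC(=O)CC(=O)OC
F4 | step 8 | (Z)-diethyl enol phosphate of F3 | CC(C)=CCC[C@]1(C)O[C@H]1CC/C(C)=C/CCC(C)=CCC/C(OP(=O)(OCC)OCC)=C/C(=O)OC
F5 | step 8 | acyclic (2E)-3-methyl-2-enoate with the (S,S)-epoxide | CC(C)=CCC[C@]1(C)O[C@H]1CC/C(C)=C/CCC(C)=CCC/C(C)=C/C(=O)OC
F6 | step 8 | Δ7 isomer of 14 (9α-H) | CC(C)=CCC[C@]1(C)[C@@H](O)CC[C@]2(C)[C@@H](CC/C(C)=C/C(=O)OC)C(C)=CC[C@@H]12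
F7 | step 6 | allylic phenyl sulfone, precursor of 8 (sulfone carbon unassigned) | CC(C)=CC(C[C@]1(C)O[C@H]1CC/C(C)=C/CCC(C)=C=C)S(=O)(=O)c2ccccc2
F8 | step 10 | 3-ketone from 14 | CC(C)=CCC[C@]1(C)C(=O)CC[C@]2(C)C(CC/C(C)=C/C(=O)OC)=C(C)CC[C@@H]12
F9 | step 10 | tosylhydrazone of F8 | CC(C)=CCC[C@]1(C)C(=NNS(=O)(=O)c3ccc(C)cc3)CC[C@]2(C)C(CC/C(C)=C/C(=O)OC)=C(C)CC[C@@H]12
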